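## Structural features

The target is a 1-benzofuran-2(3H)-one: a five-membered aryl lactone (ring B: O1, C2, C3, C3a, C7a) fused to a benzene ring (ring A: C3a, C4, C5, C6, C7, C7a) in which all six carbons are substituted. Ring A carries a methoxy group at C4, a 3-phenylpropanoyl ketone at C5, free hydroxyls at C6 and C7, and the lactone oxygen at C7a. C3 carries an exocyclic benzylidene group. There is no stereocentre. The only stereochemical element is the C3=CH double bond, which is Z: phenyl lies on the side of the C2 carbonyl and the vinyl hydrogen faces the C4 methoxy group. This is the isomer that avoids the clash between phenyl and OMe, so it should be reachable under equilibrating conditions.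

The fragile groups are the C6/C7 catechol (part of a pyrogallol-type edge, oxidation-prone in base), the aryl lactone (opened by bases and nucleophiles), the benzylidene lactone (Michael acceptor, photoisomerisable) and the enolisable CH2 next to the C5 ketone.

The real difficulty is twofold. First, ring A is hexasubstituted with four differentiated oxygens and two carbon substituents, both ortho to the C4 methoxy group. Second, the C9 unit on C3a is joined to ring A through its central carbon (C3 bears ring A, the carboxyl carbon C2 and the benzylidene carbon), whereas the C9 unit on C5 is joined through its terminal carbonyl carbon.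

The key step exploits this relation. The chain Ph–CH=C3(–)–C2(=O)–O on C3a is the 1,2-shifted, oxidised isomer of the chain Ph–CH2–CH2–C(=O)– on C5. If the benzylic carbon is moved back from C3 to C2, ring A with its two chains (on C3a and C5, flanking C4) gains a mirror plane through C4 and C7.

## Logic of the disconnections

**15 to 12.** The lactone bond O1–C2 is opened to a carboxylic acid and a phenol, water is added back across C3=CH, and the C7 and C7a oxygens (target numbering) are tied into a diphenylmethylene ketal; 14 and 13 are the stations on the way. The cut is made here because the double-bond geometry is the thermodynamic one and can be left to an acid-equilibrated elimination, and because the catechol should be unmasked only at the end. Gain: the Michael acceptor, the aryl lactone and the free catechol are all absent from 12. Demand: the forward step must hydrolyse the ketal, close the five-membered lactone and lose water in acid without touching the methyl ether or the ketone.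

**12 to 11 (key disconnection).** The bond C3–CH2Ph is cut and the benzylic carbon is returned to C2, which changes from a carboxyl carbon back to a ketone carbon; hydroxide is removed. C3 is the one carbon of the target with unusual connectivity, and this single 1,2-shift converts it into the carbonyl carbon of an ordinary aryl ketone. Gain: the tetrasubstituted carbinol carbon on a hexasubstituted ring becomes a linear aryl–C(=O)–C(=O)–CH2Ph chain with the same carbon skeleton as the other chain. Demand: hydroxide must add to the 1,2-dicarbonyl unit of 11 and trigger the shift faster than the enolised form is consumed otherwise, and the second ketone must stay untouched.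

**11 to 10 to 9.** The oxygen on the α-carbon of one chain is removed in two stages (C=O to CH–OH, then C–O to C–H). After this the two chains on the ring are identical. Gain: 9 needs only one kind of side chain. Demand: oxidation of one chain only. The forward step relies on a dianion (phenoxide plus one enolate). It also relies on the fact that either chain of 9 leads to 15, since 8 has a mirror plane and the ketal is lost at the end.

**9 to 8.** The two C–O bonds at the ketal carbon are cut. The ketal masks the oxidation-prone trihydroxy edge for the basic and oxidative steps and leaves a single acidic hydroxyl. Gain: 8 is mirror-symmetric (plane through the methoxy-bearing carbon and the central hydroxyl-bearing carbon). Demand: the ketal must bridge the central oxygen and one outer oxygen; both choices give the same compound.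

**8 to 5 and two molecules of 6.** Both aryl–C(=O) bonds are cut; 7 is the half-way station. The two free positions of 5 are equivalent, each ortho to a hydroxyl and to the methoxy group and para to a hydroxyl. Gain: the fully substituted ring is completed in one operation from a symmetric triol and one carboxylic acid. Demand: the second acylation must overcome the deactivation caused by the first, and the methoxy group must survive the Lewis acid.

**5 to 4 to 3 to 1.** Three O–benzyl bonds are restored, the O–CH3 bond is cut, and the phenolic C–O bond is traced back to a C–CHO bond (2 is the formate on the way). The 1,2,3,5-oxygen pattern with one distinct para oxygen is thereby bought as a gallaldehyde pattern. Demand: aryl migration in the peracid oxidation, which the three alkoxy groups ensure.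

## Other disconnections considered

**Alternative 1:** (the first that comes to mind) Cut the exocyclic C3=CH bond. The forward key step is a Knoevenagel-type condensation of the C3-unsubstituted lactone A1 with benzaldehyde.
- Structure: A1 needs a CH2CO2H arm on the last free ring position of 7, installed by chemistry unrelated to that used for the C5 chain (hydroxyalkylation with glyoxylic acid, reduction, lactonisation), all on an unprotected pyrogallol.
- Mechanism: the base-mediated condensation meets three liabilities at once: opening of the aryl lactone by the amine or alkoxide, the free catechol, and a second acidic CH2 (next to the C5 ketone) that can also condense with the aldehyde.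
- Step economy: counted from 7 it is no shorter than the chosen route from 8, and it uses two different carbon sources for the two arms where the chosen plan uses one.

**Alternative 2:** Cut the C3a–C3 bond. The forward key step is a Friedel–Crafts hydroxyalkylation of 7 at its last free position with ethyl phenylpyruvate (TiCl4), giving hydroxy ester A2, followed by lactonisation and dehydration. On paper this is the shortest plan.
- Mechanism: the electrophile is a ketone that rests largely as its enol and can condense with itself under Lewis acids.
- Structure: the bond must be made intermolecularly at a position flanked by OMe and OH to give a tetrasubstituted carbon. The tertiary benzylic carbinol formed on so electron-rich a ring can ionise again and alkylate a second arene.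
- Preference: the chosen plan makes the hindered aryl–carbon bond as an irreversible acylation and builds the tetrasubstituted carbon afterwards by an intramolecular shift, with no bimolecular step at the congested carbon. The acid variant of this alternative is kept as the fallback for the key step.

**Alternative 3:** Cut C2–C3 and O1–C2, with C2 supplied by carbon monoxide. The forward key step is a hydrocarbonylative lactonisation (CO, Pd(OAc)2, diphosphine) of the 2-alkynylphenol A3, itself reached from 7 by halogenation and Sonogashira coupling.
- Mechanism: syn addition of hydrogen and the acyl group across the alkyne puts phenyl on the side of ring A. The primary product would be the E isomer A4, in which phenyl collides with the C4 methoxy group, so a separate isomerisation would be needed.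
- Mechanism: the same catalysts promote 5-endo-dig attack of the phenol oxygen on the alkyne, a direct competitor.
- Step economy: three metal-mediated operations on a free pyrogallol, against none in the chosen plan.

Key step: step 8

**Remarks on the chemistry (assumptions).**
- 3,4,5-Tris(benzyloxy)benzaldehyde (1) and 3-phenylpropanoic acid (6) are taken as the commercial starting materials.
- Compounds 10, 12, 13 and 14 are racemic; their single stereocentre is erased later.
- Compounds 10 to 12 are drawn for reaction of the chain next to the ketal oxygen (C4 of the benzodioxole). Because 8 is mirror-symmetric and the ketal is removed in step 9, reaction of the other chain would lead to the same 15.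
- Ring positions of the target are given in benzofuranone numbering.

## Route

Step 1
Reactants: 1 3,4,5-tris(benzyloxy)benzaldehyde
Product: 3 3,4,5-tris(benzyloxy)phenol, via 3,4,5-tris(benzyloxy)phenyl formate 2 (not isolated)
Conditions: mCPBA (1.3 equiv), CH2Cl2, 0 °C to rt; then K2CO3 (0.1 equiv), MeOH, rt
Reagents that add atoms: 3-chloroperoxybenzoic acid (mCPBA), O=C(OO)c1cccc(Cl)c1
Why: Baeyer–Villiger (Dakin-type) oxidation; the electron-rich trialkoxyphenyl group migrates in preference to hydrogen, and the aryl formate 2 is methanolysed in the same flask. Benzyl ethers are inert to both reagents.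

Step 2
Reactants: 3 3,4,5-tris(benzyloxy)phenol
Product: 4 1,2,3-tris(benzyloxy)-5-methoxybenzene
Conditions: MeI, K2CO3, acetone, reflux
Reagents that add atoms: iodomethane, CI
Why: Williamson ether synthesis on the only free phenol; this fixes the oxygen that becomes the C4 methoxy group of the target.

Step 3
Reactants: 4 1,2,3-tris(benzyloxy)-5-methoxybenzene
Product: 5 5-methoxybenzene-1,2,3-triol
Conditions: H2 (1 atm), Pd/C (10%), EtOAc/MeOH, rt; filtered and concentrated under Ar, used at once
Reagents that add atoms: none
Why: Hydrogenolysis of the three benzyl ethers; the methyl ether is untouched. The benzyl groups are removed here, before any alkene exists in the molecule.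

Step 4
Reactants: 5 5-methoxybenzene-1,2,3-triol; 6 3-phenylpropanoic acid (3 equiv)
Product: 8 1,1'-(4,5,6-trihydroxy-2-methoxy-1,3-phenylene)bis(3-phenylpropan-1-one), via 1-(2,3,4-trihydroxy-6-methoxyphenyl)-3-phenylpropan-1-one 7 (not isolated)
Conditions: BF3·OEt2 (neat), 90 °C, Ar; then MeOH/H2O, reflux
Reagents that add atoms: none
Why: Twofold Friedel–Crafts acylation (through aryl esters and Fries-type transfer) at the two equivalent ring positions, each ortho to OH and OMe and para to OH. Both ketones end up chelated to an ortho hydroxyl, and aqueous methanol cleaves the boron chelates.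

Step 5
Reactants: 8 1,1'-(4,5,6-trihydroxy-2-methoxy-1,3-phenylene)bis(3-phenylpropan-1-one)
Product: 9 1,1'-(7-hydroxy-5-methoxy-2,2-diphenyl-1,3-benzodioxole-4,6-diyl)bis(3-phenylpropan-1-one)
Conditions: Ph2CCl2 (1.3 equiv), Ph2O, 170 °C, N2 sweep
Reagents that add atoms: dichlorodiphenylmethane, ClC(Cl)(c1ccccc1)c1ccccc1
Why: Ketalisation of a vicinal dihydroxy pair as the diphenylmethylene ketal. Only the central oxygen with one outer oxygen can form the five-membered dioxole, and by the mirror symmetry of 8 both choices give the same compound. The third hydroxyl stays hydrogen-bonded to its ketone.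

Step 6
Reactants: 9 1,1'-(7-hydroxy-5-methoxy-2,2-diphenyl-1,3-benzodioxole-4,6-diyl)bis(3-phenylpropan-1-one)
Product: 10 2-hydroxy-1-[7-hydroxy-5-methoxy-2,2-diphenyl-6-(3-phenylpropanoyl)-1,3-benzodioxol-4-yl]-3-phenylpropan-1-one (racemic)
Conditions: KN(SiMe3)2 (2.1 equiv), THF, −78 °C; then 2-(phenylsulfonyl)-3-phenyloxaziridine (1.1 equiv), −78 °C; AcOH quench
Reagents that add atoms: 2-(phenylsulfonyl)-3-phenyloxaziridine, O=S(=O)(c1ccccc1)N1OC1c1ccccc1
Why: Enolate hydroxylation with an N-sulfonyloxaziridine (Davis oxidation); the first equivalent of base gives the potassium phenoxide and the second a single ketone enolate, since a second enolate would need a trianion and a third equivalent of base. The enolate is expected on the C4 chain, whose carbonyl is not held in the phenoxide chelate. The new carbinol centre forms as a racemate and is erased in step 7.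

Step 7
Reactants: 10 2-hydroxy-1-[7-hydroxy-5-methoxy-2,2-diphenyl-6-(3-phenylpropanoyl)-1,3-benzodioxol-4-yl]-3-phenylpropan-1-one
Product: 11 1-[7-hydroxy-5-methoxy-2,2-diphenyl-6-(3-phenylpropanoyl)-1,3-benzodioxol-4-yl]-3-phenylpropane-1,2-dione
Conditions: Dess–Martin periodinane (1.3 equiv), CH2Cl2, 0 °C to rt
Reagents that add atoms: none
Why: Dess–Martin oxidation of the secondary α-ketol to the vicinal dione, which is expected to rest largely as its enol. The hydrogen-bonded phenol, the ketal and the second ketone should be inert under these near-neutral conditions.

Step 8
Reactants: 11 1-[7-hydroxy-5-methoxy-2,2-diphenyl-6-(3-phenylpropanoyl)-1,3-benzodioxol-4-yl]-3-phenylpropane-1,2-dione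
Product: 12 2-hydroxy-2-[7-hydroxy-5-methoxy-2,2-diphenyl-6-(3-phenylpropanoyl)-1,3-benzodioxol-4-yl]-3-phenylpropanoic acid (racemic)
Conditions: KOH (10 equiv), H2O/1,4-dioxane (1:1), degassed, Ar, 80 °C; then 1 M HCl to pH 3, 0 °C
Reagents that add atoms: potassium hydroxide, [K+].[OH-]
Why: Benzilic acid rearrangement: hydroxide adds to the benzyl-side carbonyl of the vicinal dione (the more electrophilic and less hindered one, the aryl-side carbonyl being flanked by two ortho oxygens), and the tetrahedral oxyanion pushes the benzyl group with its bonding pair onto the neighbouring aryl ketone carbon; this creates the C3–CH2Ph bond and the fully substituted carbinol C3, while the attacked carbon becomes the carboxylate C2 (addition at the other carbonyl followed by aryl migration would give the same acid). Proton transfer to the α-hydroxy carboxylate is irreversible and drains the enolate of the dione, which is only a reservoir in equilibrium with the keto form. The closest known case is the conversion of 1,3-diphenylpropane-1,2-dione, as formed from chalcone oxide, into 2-hydroxy-2,3-diphenylpropanoic acid by alkali. No ring is closed in this step; ring B closes in step 9 by 5-exo-trig attack of the freed C7a hydroxyl on the carboxyl group. The one new stereocentre, C3, arises as a racemate and needs no control because step 9 turns it into the sp2 carbon of the benzylidene lactone. The step needs chemoselectivity for the dione over the remaining 3-phenylpropanoyl ketone, which is secured because a simple ketone cannot rearrange and is further deactivated as the chelated potassium phenoxide. The ketal keeps the catechol out of reach of autoxidation in base, and exclusion of oxygen prevents oxidative cleavage of the enolate.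

Step 9
Reactants: 12 2-hydroxy-2-[7-hydroxy-5-methoxy-2,2-diphenyl-6-(3-phenylpropanoyl)-1,3-benzodioxol-4-yl]-3-phenylpropanoic acid
Product: 15 (3Z)-3-benzylidene-6,7-dihydroxy-4-methoxy-5-(3-phenylpropanoyl)-1-benzofuran-2(3H)-one, via ketal-free hydroxy acid 13 (not isolated), via 3-benzyl-3-hydroxy lactone 14 (not isolated)
Conditions: AcOH/H2O (4:1), 100 °C, Ar; concentrate; then TsOH·H2O (0.2 equiv), toluene, 80 °C, dark
Reagents that add atoms: none
Why: Acid hydrolysis of the diphenylmethylene ketal frees the C7 and C7a hydroxyls, and the C7a hydroxyl closes the lactone on the carboxyl group (5-exo-trig, the only five-membered ring available). The tertiary benzylic carbinol, para to the C6 hydroxyl and ortho to the methoxy group, then ionises easily (p-quinone methide type) and loses a benzylic proton (E1 dehydration). Protonation and deprotonation at the benzylidene carbon are reversible in acid, so the double bond should settle as Z, with phenyl beside the lactone carbonyl and away from the C4 methoxy group.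

## Compound list

1 | 3,4,5-tris(benzyloxy)benzaldehyde | O=Cc1cc(OCc2ccccc2)c(OCc2ccccc2)c(OCc2ccccc2)c1 | starting material
2 | 3,4,5-tris(benzyloxy)phenyl formate (not isolated) | O=COc1cc(OCc2ccccc2)c(OCc2ccccc2)c(OCc2ccccc2)c1 | intermediate
3 | 3,4,5-tris(benzyloxy)phenol | Oc1cc(OCc2ccccc2)c(OCc2ccccc2)c(OCc2ccccc2)c1 | intermediate
4 | 1,2,3-tris(benzyloxy)-5-methoxybenzene | COc1cc(OCc2ccccc2)c(OCc2ccccc2)c(OCc2ccccc2)c1 | intermediate
5 | 5-methoxybenzene-1,2,3-triol | COc1cc(O)c(O)c(O)c1 | intermediate
6 | 3-phenylpropanoic acid | OC(=O)CCc1ccccc1 | starting material
7 | 1-(2,3,4-trihydroxy-6-methoxyphenyl)-3-phenylpropan-1-one (not isolated) | COc1cc(O)c(O)c(O)c1C(=O)CCc1ccccc1 | intermediate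
8 | 1,1'-(4,5,6-trihydroxy-2-methoxy-1,3-phenylene)bis(3-phenylpropan-1-one) | COc1c(C(=O)CCc2ccccc2)c(O)c(O)c(O)c1C(=O)CCc1ccccc1 | intermediate
9 | 1,1'-(7-hydroxy-5-methoxy-2,2-diphenyl-1,3-benzodioxole-4,6-diyl)bis(3-phenylpropan-1-one) | COc1c(C(=O)CCc2ccccc2)c(O)c2OC(c3ccccc3)(c3ccccc3)Oc2c1C(=O)CCc1ccccc1 | intermediate
10 | 2-hydroxy-1-[7-hydroxy-5-methoxy-2,2-diphenyl-6-(3-phenylpropanoyl)-1,3-benzodioxol-4-yl]-3-phenylpropan-1-one (racemic) | COc1c(C(=O)CCc2ccccc2)c(O)c2OC(c3ccccc3)(c3ccccc3)Oc2c1C(=O)C(O)Cc1ccccc1 | intermediate
11 | 1-[7-hydroxy-5-methoxy-2,2-diphenyl-6-(3-phenylpropanoyl)-1,3-benzodioxol-4-yl]-3-phenylpropane-1,2-dione | COc1c(C(=O)CCc2ccccc2)c(O)c2OC(c3ccccc3)(c3ccccc3)Oc2c1C(=O)C(=O)Cc1ccccc1 | intermediate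
12 | 2-hydroxy-2-[7-hydroxy-5-methoxy-2,2-diphenyl-6-(3-phenylpropanoyl)-1,3-benzodioxol-4-yl]-3-phenylpropanoic acid (racemic) | COc1c(C(=O)CCc2ccccc2)c(O)c2OC(c3ccccc3)(c3ccccc3)Oc2c1C(O)(Cc1ccccc1)C(=O)O | intermediate
13 | 2-hydroxy-3-phenyl-2-[2,3,4-trihydroxy-6-methoxy-5-(3-phenylpropanoyl)phenyl]propanoic acid (racemic, not isolated) | COc1c(C(=O)CCc2ccccc2)c(O)c(O)c(O)c1C(O)(Cc1ccccc1)C(=O)O | intermediate
14 | 3-benzyl-3,6,7-trihydroxy-4-methoxy-5-(3-phenylpropanoyl)-1-benzofuran-2(3H)-one (racemic, not isolated) | COc1c(C(=O)CCc2ccccc2)c(O)c(O)c2OC(=O)C(O)(Cc3ccccc3)c12 | intermediate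
15 | (3Z)-3-benzylidene-6,7-dihydroxy-4-methoxy-5-(3-phenylpropanoyl)-1-benzofuran-2(3H)-one | COc1c(C(=O)CCc2ccccc2)c(O)c(O)c2c1/C(=C/c1ccccc1)C(=O)O2 | target

## Step count and least certain steps

Total step count: 9. Longest linear sequence: 9 steps (1 to 15); 6 enters in step 4.

**Step 8 (key step).** The dione may be held back as its conjugated enolate (deprotonation at the benzylic CH2), which slows hydroxide addition. While it waits, aldol-type self-condensation can take over, and oxidative cleavage of the enolate can occur if oxygen leaks in. Fallback: this sets out from 5 and comes back at 13. Compound 5 is acylated with only one equivalent of 6 so that 7 is isolated. Its last free ring position is then hydroxyalkylated with phenylpyruvic acid under Brønsted or Lewis acid promotion (Friedel–Crafts hydroxyalkylation), which should give 13 directly. Compound 13 closes to 14 and is dehydrated to 15 under the conditions of step 9. This way makes no compound outside the list (F0).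

**Step 4.** The second acylation may stall after the first, because the boron chelate of the mono-ketone withdraws electron density from the ring. Prolonged heating with the Lewis acid may also cleave the methyl ether once it is flanked by two carbonyl groups. Fallback: this sets out from 4 and comes back at 8. The tribenzyl ether 4 is acylated twice with the mixed anhydride of 6 ((CF3CO)2O, H3PO4 cat., CH2Cl2), a Lewis-acid-free acylation of a tetraalkoxybenzene, to give 1,1'-[4,5,6-tris(benzyloxy)-2-methoxy-1,3-phenylene]bis(3-phenylpropan-1-one) F1. Hydrogenolysis (H2, Pd/C) then gives 8.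

**Step 6.** Enolisation may not stop cleanly at one chain, proton exchange between enolate and product may lead to double hydroxylation, and the phenoxide ring may compete for the oxidant. Which of the two chains reacts is not critical, for the reason given in the remarks. Fallback: this sets out from 9 and comes back at 11, bypassing 10 and step 7. The enol of 9 is nitrosated under acid (isoamyl nitrite, dry HCl, THF, 0 °C) to give the α-oximino ketone (2E)-2-(hydroxyimino)-1-[7-hydroxy-5-methoxy-2,2-diphenyl-6-(3-phenylpropanoyl)-1,3-benzodioxol-4-yl]-3-phenylpropan-1-one F2. Transoximation with aqueous glyoxylic acid in AcOH then releases 11.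

**Step 9.** Loss of water from the tertiary carbinol may be incomplete or reversible in the aqueous stage, ketal hydrolysis may lag behind, the double bond may not fully equilibrate to Z, and the quinone-methide-type cation may be intercepted intermolecularly. Fallback: this sets out from 12 and comes back at 15, with the alkene made before the catechol is unmasked.
- The acid is esterified (Me3SiCHN2, MeOH/toluene, 0 °C) to methyl 2-hydroxy-2-[7-hydroxy-5-methoxy-2,2-diphenyl-6-(3-phenylpropanoyl)-1,3-benzodioxol-4-yl]-3-phenylpropanoate F3.
- The tertiary alcohol is eliminated through its chlorosulfite (SOCl2, pyridine, 0 °C) to methyl (2Z)-2-[7-hydroxy-5-methoxy-2,2-diphenyl-6-(3-phenylpropanoyl)-1,3-benzodioxol-4-yl]-3-phenylprop-2-enoate F4.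
- Hot aqueous acetic acid then removes the ketal, and the freed hydroxyl closes the lactone on the ester to give 15. Any E-configured material would pass through A4 and equilibrate to 15 in the acid.

## Further compounds

F0 | step 8 | none | none
F1 | step 4 | 1,1'-[4,5,6-tris(benzyloxy)-2-methoxy-1,3-phenylene]bis(3-phenylpropan-1-one) | COc1c(C(=O)CCc2ccccc2)c(OCc2ccccc2)c(OCc2ccccc2)c(OCc2ccccc2)c1C(=O)CCc1ccccc1
F2 | step 6 | (2E)-2-(hydroxyimino)-1-[7-hydroxy-5-methoxy-2,2-diphenyl-6-(3-phenylpropanoyl)-1,3-benzodioxol-4-yl]-3-phenylpropan-1-one | COc1c(C(=O)CCc2ccccc2)c(O)c2OC(c3ccccc3)(c3ccccc3)Oc2c1C(=O)/C(Cc1ccccc1)=N/O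
F3 | step 9 | methyl 2-hydroxy-2-[7-hydroxy-5-methoxy-2,2-diphenyl-6-(3-phenylpropanoyl)-1,3-benzodioxol-4-yl]-3-phenylpropanoate (racemic) | COC(=O)C(O)(Cc1ccccc1)c1c(OC)c(C(=O)CCc2ccccc2)c(O)c2OC(c3ccccc3)(c3ccccc3)Oc12
F4 | step 9 | methyl (2Z)-2-[7-hydroxy-5-methoxy-2,2-diphenyl-6-(3-phenylpropanoyl)-1,3-benzodioxol-4-yl]-3-phenylprop-2-enoate | COC(=O)/C(=C\c1ccccc1)c1c(OC)c(C(=O)CCc2ccccc2)c(O)c2OC(c3ccccc3)(c3ccccc3)Oc12
A1 | alternative 1 | 6,7-dihydroxy-4-methoxy-5-(3-phenylpropanoyl)-1-benzofuran-2(3H)-one | COc1c(C(=O)CCc2ccccc2)c(O)c(O)c2OC(=O)Cc12
A2 | alternative 2 | ethyl 2-hydroxy-3-phenyl-2-[2,3,4-trihydroxy-6-methoxy-5-(3-phenylpropanoyl)phenyl]propanoate (racemic) | CCOC(=O)C(O)(Cc1ccccc1)c1c(O)c(O)c(O)c(C(=O)CCc2ccccc2)c1OC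
A3 | alternative 3 | 1-[2,3,4-trihydroxy-6-methoxy-5-(phenylethynyl)phenyl]-3-phenylpropan-1-one | COc1c(C#Cc2ccccc2)c(O)c(O)c(O)c1C(=O)CCc1ccccc1
A4 | alternative 3 | (3E)-3-benzylidene-6,7-dihydroxy-4-methoxy-5-(3-phenylpropanoyl)-1-benzofuran-2(3H)-one | COc1c(C(=O)CCc2ccccc2)c(O)c(O)c2c1/C(=C\c1ccccc1)C(=O)O2
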